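**Plan**

1. Locants: C1–C13 are the caryophyllane carbons (C4 is the O-bearing quaternary carbon, C5 the adjacent CH). Primed locants are the chromenone part: O1', C4' (CH2), C4a', C5' (C–OH), C6', C7' (C=O), C8' (CMe2), C8a' (enol ether carbon).
2. Retrosynthesis cuts, in order: the C6'–acyl bond; the C4a'–C5' bond of the carbocycle (ring-closing C-acylation of the cyclic enol ether by an acylketene); the C6'–C7' bond (Claisen condensation); the C8'–C8a' bond (ester enolate plus δ-lactone); the O1'–C4 and C4'–C5 bonds ([4+2] addition of methylidene Meldrum's acid to caryophyllene).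
3. Forward: the pyran ring arises first, as a δ-lactone on C4/C5 of caryophyllene. The chain C8'–C7'–C6'–C5' is then joined to the lactone carbon, dehydration gives the cyclic enol ether, the carbocycle closes last, and the acyl group is attached at the end.
4. Feature that makes the key event possible: the enol ether O1'–C8a'=C4a' makes C4a' a carbon nucleophile. The quaternary C8' holds the ketene carbon C5' six atoms away and turns the competing oxygen closure onto C8a' into a four-membered ring.
5. Stereochemistry: C1 and C9 come from (−)-β-caryophyllene. C4 and C5 come from the suprafacial [4+2] addition to the E-C4=C5 bond (O1' and C4' trans, C4–CH3 anti to C5–H), on the ring face opposite to the oxygen of natural (−)-caryophyllene oxide. The side-chain centre comes from (S)-2-methylbutanoic acid.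

Key step: step 6

Remark (assumption on the chemistry): the [4+2] addition of step 1 is assumed to occur on both faces of C4=C5, through the two ring conformers of caryophyllene that expose them. The (4S,5R) adduct is carried on and its facial isomer is removed at lactone 7.

**Route**

Step 1
Reactants: 1 (−)-β-caryophyllene; 2 Meldrum's acid; 3 paraformaldehyde
Product: 5 hetero-Diels–Alder adduct (pyran-fused dioxinone), via 5-methylidene Meldrum's acid 4 (not isolated)
Conditions: 1 (3 equiv), 2 (1 equiv), 3 (1.5 equiv CH2O), ethylenediammonium diacetate (10 mol%), MeCN, 25 °C; short silica pad, crude 5 taken on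
Reagents that add atoms: none
Why: domino Knoevenagel/inverse-electron-demand hetero-Diels–Alder reaction in which the very electron-poor 1-oxadiene 4 adds suprafacially to the strained E-trisubstituted C4=C5 bond with oxygen on the more substituted C4, so that O1' and C4' end trans (C4–CH3 anti to C5–H), the (4S,5R) isomer being the one formed on the face opposite to that of natural caryophyllene oxide.

Step 2
Reactants: 5 hetero-Diels–Alder adduct
Product: 7 δ-lactone, via α-carboxy lactone 6 (not isolated)
Conditions: pyridine/H2O (5:1), 100 °C; chromatography (removes the C4/C5 facial isomer)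
Reagents that add atoms: water, O
Why: hydrolysis of the cyclic ketene acetal releases acetone and the malonic half-acid 6, which decarboxylates on heating, and the buffered medium should not ionise the tertiary C4–O bond, so C4 and C5 stay as set.

Step 3
Reactants: 7 δ-lactone; 8 methyl isobutyrate
Product: 10 lactol ester, via lithium enolate 9 (not isolated)
Conditions: 8 (1.5 equiv), LiN(iPr)2 (1.5 equiv), THF, −78 °C; then 7, −78 → −40 °C; AcOH quench at −78 °C
Reagents that add atoms: none
Why: Claisen-type addition of an ester enolate to the lactone carbonyl, held at the cyclic tetrahedral lithium alkoxide by the cold quench, forms the C8'–C8a' bond, and the uncontrolled hemiketal centre is removed in step 4.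

Step 4
Reactants: 10 lactol ester
Product: 11 cyclic enol ether ester
Conditions: pyridinium p-toluenesulfonate (0.2 equiv), 4 Å MS, PhH, 80 °C
Reagents that add atoms: none
Why: acid-catalysed dehydration of the hemiketal through its oxocarbenium ion can place the double bond only between C8a' and C4a' because C8' is quaternary, and no stereocentre is formed.

Step 5
Reactants: 11 cyclic enol ether ester; 12 tert-butyl acetate
Product: 14 β-keto ester, via lithium enolate 13 (not isolated)
Conditions: 12 (3.5 equiv), LiN(iPr)2 (3.5 equiv), THF, −78 °C; then 11, −78 → 0 °C; AcOH quench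
Reagents that add atoms: none
Why: crossed Claisen condensation of the acetate enolate with the non-enolisable methyl ester, driven by deprotonation of the β-keto ester formed, under basic conditions that leave the enol ether and all stereocentres untouched.

Step 6
Reactants: 14 β-keto ester
Product: 16 ring-closed enol-dione, via acylketene 15 (not isolated)
Conditions: PhMe (0.005 M), 110 °C, slow N2 stream to carry off t-BuOH
Reagents that add atoms: none
Why: Proposed new method: heating the tert-butyl β-keto ester expels tert-butanol to give acylketene 15, whose ketene carbon C5' is attacked in the ketene plane by the nucleophilic enol ether carbon C4a'; the oxocarbenium/1,3-diketonate zwitterion then loses the C4a' proton and the product settles as the enolised vinylogous ester 16. The closest known reaction types are the hetero-Diels–Alder reaction of acylketenes with vinyl ethers, which begins with the same C–C bond formation, and the Effenberger C-acylation of enol ethers by malonyl chlorides; using this bond formation to close a carbocyclic 1,3-dione ring is the new element. The carbocycle closes in a 6-(enolendo)-exo-dig mode, the enol ether π bond lying inside the new ring and the ketene C=O outside it, assisted by the gem-dimethyl group at C8'. No stereocentre is created, and C1, C4, C5, C9 and the exocyclic methylidene are spectators. The step needs C-acylation at C4a' in place of the usual oxygen closure of an acylketene on an enol ether, of oxygen trapping and of dimerisation: oxygen closure onto C8a' would need a four-membered ring because only C8' lies between the ketone and C8a', the substrate carries no OH or NH group, and high dilution with removal of tert-butanol holds back dimerisation and the return to 14. The product is the vinylogous ester of a cyclic β-diketone, so the closure should be strongly downhill and not reversible.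

Step 7
Reactants: 16 ring-closed enol-dione; 17 (S)-2-methylbutanoic acid
Product: 19 target CNP0591516.1, via enol ester 18 (not isolated)
Conditions: 17 (1.2 equiv), DCC (1.3 equiv), DMAP (1.2 equiv), CH2Cl2, 0 → 25 °C
Reagents that add atoms: none
Why: carbodiimide esterification of the enol followed by the DMAP-mediated O→C acyl shift of the enol ester (the usual C-acylation of cyclic 1,3-diones) places the acyl group on C6', the only carbon between the two carbonyls, and the (S) centre is carried over from the acid because no strong base is present.

**Compound list**

1 | (−)-β-caryophyllene, (1R,4E,9S)-4,11,11-trimethyl-8-methylidenebicyclo[7.2.0]undec-4-ene | C=C1CC/C=C(\C)CC[C@@H]2[C@@H]1CC2(C)C | starting material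
2 | Meldrum's acid, 2,2-dimethyl-1,3-dioxane-4,6-dione | CC1(C)OC(=O)CC(=O)O1 | starting material
3 | paraformaldehyde (used as formaldehyde, CH2O) | C=O | starting material
4 | 5-methylidene Meldrum's acid, 2,2-dimethyl-5-methylidene-1,3-dioxane-4,6-dione | C=C1C(=O)OC(C)(C)OC1=O | intermediate
5 | hetero-Diels–Alder adduct: a 2,2-dimethyl-1,3-dioxin-4-one whose C5=C6 bond is shared with a dihydropyran ring (dioxinone C5 = C4a', bonded to the pyran CH2 C4'; dioxinone C6 = C8a', bonded to O1'); O1' sits on C4 and C4' on C5 of the (1R,4S,5R,9S)-4,11,11-trimethyl-8-methylidenebicyclo[7.2.0]undecane unit, C4–CH3 anti to C5–H | C=C1CC[C@@H]2CC3=C(O[C@@]2(C)CC[C@@H]2[C@@H]1CC2(C)C)OC(C)(C)OC3=O | intermediate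
6 | α-carboxy-δ-lactone: 2-oxotetrahydropyran-3-carboxylic acid fused as in 5 (lactone O on C4, ring CH2 on C5; carboxyl-bearing carbon as a mixture of epimers) | C=C1CC[C@@H]2CC(C(=O)O)C(=O)O[C@@]2(C)CC[C@@H]2[C@@H]1CC2(C)C | intermediate
7 | δ-lactone: 3-[(1R,4S,5R,9S)-4-hydroxy-4,11,11-trimethyl-8-methylidenebicyclo[7.2.0]undecan-5-yl]propanoic acid lactonised onto the C4 hydroxyl | C=C1CC[C@@H]2CCC(=O)O[C@@]2(C)CC[C@@H]2[C@@H]1CC2(C)C | intermediate
8 | methyl isobutyrate (methyl 2-methylpropanoate) | CC(C)C(=O)OC | starting material
9 | lithium enolate of methyl isobutyrate | CC(C)=C(OC)O[Li] | intermediate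
10 | lactol ester: methyl 2-(2-hydroxytetrahydropyran-2-yl)-2-methylpropanoate, the tetrahydropyran being the ring of 7 with its carbonyl carbon turned into the hemiketal carbon (epimer mixture there, otherwise (1R,4S,5R,9S); in equilibrium with the open δ-hydroxy ketone) | C=C1CC[C@@H]2CCC(O)(C(C)(C)C(=O)OC)O[C@@]2(C)CC[C@@H]2[C@@H]1CC2(C)C | intermediate
11 | cyclic enol ether ester: methyl 2-(3,4-dihydro-2H-pyran-6-yl)-2-methylpropanoate, the dihydropyran O1'–C8a'=C4a'–C4' being fused through O1'–C4 and C4'–C5 to the (1R,4S,5R,9S) bicycloundecane | C=C1CC[C@@H]2CC=C(C(C)(C)C(=O)OC)O[C@@]2(C)CC[C@@H]2[C@@H]1CC2(C)C | intermediate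
12 | tert-butyl acetate | CC(=O)OC(C)(C)C | starting material
13 | lithium enolate of tert-butyl acetate | C=C(O[Li])OC(C)(C)C | intermediate
14 | β-keto ester: tert-butyl 4-(3,4-dihydro-2H-pyran-6-yl)-4-methyl-3-oxopentanoate, same fused dihydropyran as in 11 | C=C1CC[C@@H]2CC=C(C(C)(C)C(=O)CC(=O)OC(C)(C)C)O[C@@]2(C)CC[C@@H]2[C@@H]1CC2(C)C | intermediate
15 | acylketene: O=C=CH–CO–CMe2– attached to C8a' of the same fused dihydropyran | C=C1CC[C@@H]2CC=C(C(C)(C)C(=O)C=C=O)O[C@@]2(C)CC[C@@H]2[C@@H]1CC2(C)C | intermediate
16 | ring-closed enol-dione: 5'-hydroxy-8',8'-dimethyl-3',4'-dihydro-2'H-chromen-7'(8'H)-one fused at C2'–C3' (= C4–C5) to the nine-membered ring of (1R,4S,5R,9S)-4,11,11-trimethyl-8-methylidenebicyclo[7.2.0]undecane | C=C1CC[C@@H]2CC3=C(O[C@@]2(C)CC[C@@H]2[C@@H]1CC2(C)C)C(C)(C)C(=O)C=C3O | intermediate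
17 | (S)-2-methylbutanoic acid | CC[C@H](C)C(=O)O | starting material
18 | enol ester: 5'-O-[(S)-2-methylbutanoyl] derivative of 16 | C=C1CC[C@@H]2CC3=C(O[C@@]2(C)CC[C@@H]2[C@@H]1CC2(C)C)C(C)(C)C(=O)C=C3OC(=O)[C@@H](C)CC | intermediate
19 | CNP0591516.1: 6'-[(S)-2-methylbutanoyl] derivative of 16 | C=C1CC[C@@H]2CC3=C(O[C@@]2(C)CC[C@@H]2[C@@H]1CC2(C)C)C(C)(C)C(=O)C(C(=O)[C@@H](C)CC)=C3O | target

**Count**

Total steps: 7. Longest linear sequence: 7 steps (1 → 19).

**Steps most likely to fail**

1. Step 6 (Proposed new method). The ketene may fail to close on carbon: if C-acylation through the twisted six-membered transition state is slow, ketene dimerisation, return to 14, or cleavage of the tertiary alkyl enol ether by the acidic product can take over. The fallback uses known chemistry, sets out from lactone 7 and comes back at 16. Addition of iPrLi (THF, −78 °C) to 7 gives the isopropyl lactol F1. Dehydration (pyridinium p-toluenesulfonate, 4 Å MS, PhH, 80 °C) gives the isopropyl cyclic enol ether F2; an exocyclic double-bond isomer would converge in the next operation. An Effenberger cyclisation with malonyl dichloride (Et2O, −20 → 25 °C) then acylates C4a' and, through the dienol ether, the isopropyl carbon, so that C5', C6' and C7' are brought in together and the same ring 16 results.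

2. Step 1. The heterodiene may be lost before it reaches the endocyclic alkene, by condensation with a second molecule of Meldrum's acid or by an ene reaction at the exocyclic C8=C13 methylidene. In addition, the share of cycloaddition on the required ring face may be small, because the less populated conformer has to react. The fallback sets out from 1 and comes back at 7. A thermal hetero-Diels–Alder reaction with acrolein (hydroquinone, PhMe, sealed tube, 130 °C) uses a preformed, small oxadiene with the same regiochemistry and suprafacial course, and gives the unsubstituted cyclic enol ether F3. Its facial isomer is removed by chromatography, and this oxadiene may partition differently between the two faces. Oxidation of the enol ether with [C5H5NH][CrO3Cl] (pyridinium chlorochromate) in CH2Cl2 at 25 °C converts F3 into lactone 7.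

3. Step 3. Proton transfer from the lactone α-CH2 to the hindered tertiary enolate, or reversal of the addition on warming, may return 7. The fallback sets out from 7 and comes back at 10. Ring opening of 7 with MeNH(OMe)·HCl and Me3Al (CH2Cl2, 0 °C) gives the hydroxy N-methoxy-N-methylamide F4. Addition of lithium enolate 9 (3 equiv, THF, −78 → 0 °C; one equivalent is used up by the tertiary hydroxyl) passes through a chelated tetrahedral intermediate that can neither revert nor add twice. Work-up gives the δ-hydroxy ketone, which closes to lactol 10.

**Further compounds**

F1 | step 6 | isopropyl lactol: the ring of 7 with its carbonyl carbon turned into a hemiketal carbon bearing OH and isopropyl (epimer mixture there, otherwise (1R,4S,5R,9S)) | C=C1CC[C@@H]2CCC(O)(C(C)C)O[C@@]2(C)CC[C@@H]2[C@@H]1CC2(C)C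
F2 | step 6 | isopropyl cyclic enol ether: 6-isopropyl-3,4-dihydro-2H-pyran fused through O1'–C4 and C4'–C5 to the (1R,4S,5R,9S) bicycloundecane | C=C1CC[C@@H]2CC=C(C(C)C)O[C@@]2(C)CC[C@@H]2[C@@H]1CC2(C)C
F3 | step 1 | unsubstituted cyclic enol ether: 3,4-dihydro-2H-pyran fused through O1'–C4 and C4'–C5 to the (1R,4S,5R,9S) bicycloundecane | C=C1CC[C@@H]2CC=CO[C@@]2(C)CC[C@@H]2[C@@H]1CC2(C)C
F4 | step 3 | hydroxy N-methoxy-N-methylamide: 3-[(1R,4S,5R,9S)-4-hydroxy-4,11,11-trimethyl-8-methylidenebicyclo[7.2.0]undecan-5-yl]-N-methoxy-N-methylpropanamide | C=C1CC[C@H](CCC(=O)N(C)OC)[C@@](C)(O)CC[C@@H]2[C@@H]1CC2(C)C
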